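**Retrosynthetic overview**
1. The pendant lactone is made last: acylation of the free pyrrole C3–H with (S)-methylsuccinic anhydride (C20 from the chiral pool), then catalyst-controlled ketone reduction (C18) and lactonisation.
2. C9 comes from convex-face hydrogenation of a C8=C9 ene-lactone.
3. Key disconnection: C9–C9a and C1–C12 are cut together, giving an acyclic N-(5-oxoalkyl)pyrrole that carries an α-methylbutenolide; one acid-catalysed operation closes the azepine and the carbocycle and sets C12 and C13.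
4. The keto-butenolide comes from an auxiliary-controlled anti-aldol (C10, C11), a Weinreb ketone synthesis and a methacrylate ring-closing metathesis.
5. Ring order: butenolide, then azepine and carbocycle together, then pendant lactone.

Assumption and convention: tuberostemonine numbering is used (pyrrole C1–C2–C3–N4–C9a; azepine N4–C5–C6–C7–C8–C9–C9a; carbocycle C9–C10(Et)–C11(O)–C12–C1–C9a; fused lactone C11–O–C14(=O)–C13(Me)–C12; pendant lactone C18(O)–C19–C20(Me)–C21(=O)–O on C3), the given SMILES is read as (9S,10R,11R,12S,13S,18R,20S), and "core" means the tetracyclic lactone without the pendant ring (C3–H).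

**Route**

Step 1
Reactants: 1 (4R)-4-benzyl-1,3-oxazolidin-2-one; 2 butanoyl chloride
Product: 3 (4R)-4-benzyl-3-butanoyl-1,3-oxazolidin-2-one
Conditions: nBuLi, THF, −78 °C; then 2, −78 → 0 °C
Reagents that add atoms: none
Why: N-acylation of the lithiated oxazolidinone (standard Evans auxiliary loading); no new stereocentre.

Step 2
Reactants: 3 (4R)-4-benzyl-3-butanoyl-1,3-oxazolidin-2-one; 4 (E)-cinnamaldehyde
Product: 6 (4R)-4-benzyl-3-[(2S,3S,4E)-2-ethyl-3-hydroxy-5-phenylpent-4-enoyl]-1,3-oxazolidin-2-one, via aldol trimethylsilyl ether 5 (not isolated)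
Conditions: MgCl2 (10 mol %), Et3N, TMSCl, EtOAc, 23 °C; then TFA, MeOH
Reagents that add atoms: none
Why: Evans MgCl2-catalysed direct anti-aldol: the Mg-chelated Z-enolate reacts through a boat transition state on the face remote from the benzyl group, so the (R)-auxiliary gives the (2S,3S)-anti adduct, which fixes C10 (ethyl) and C11 (oxygen) of the target.

Step 3
Reactants: 6 (4R)-4-benzyl-3-[(2S,3S,4E)-2-ethyl-3-hydroxy-5-phenylpent-4-enoyl]-1,3-oxazolidin-2-one
Product: 7 (2S,3S,4E)-2-ethyl-3-hydroxy-N-methoxy-N-methyl-5-phenylpent-4-enamide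
Conditions: MeNHOMe·HCl, AlMe3, THF, 0 °C; aq. work-up
Reagents that add atoms: N,O-dimethylhydroxylamine hydrochloride, CNOC.Cl
Why: Weinreb transamidation of the β-hydroxy imide with the aluminium amide, assisted by the free hydroxyl, releases the auxiliary without touching either stereocentre.

Step 4
Reactants: 8 1H-pyrrole; 9 1,4-dibromobutane
Product: 10 1-(4-bromobutyl)-1H-pyrrole
Conditions: NaH, DMF, 0 °C; then 9 (3 equiv), 0 → 23 °C
Reagents that add atoms: none
Why: SN2 N-alkylation of sodium pyrrolide, with excess dibromide to suppress double alkylation.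

Step 5
Reactants: 7 (2S,3S,4E)-2-ethyl-3-hydroxy-N-methoxy-N-methyl-5-phenylpent-4-enamide; 10 1-(4-bromobutyl)-1H-pyrrole
Product: 12 (1E,3S,4S)-4-ethyl-3-hydroxy-1-phenyl-9-(1H-pyrrol-1-yl)non-1-en-5-one, via Grignard reagent 11 (not isolated)
Conditions: Mg, THF, 45 °C; then 7 (0.45 equiv), THF, −20 → 0 °C; aq. NH4Cl
Reagents that add atoms: none
Why: Weinreb ketone synthesis: one equivalent of 11 deprotonates the hydroxyl, the second adds to give a chelated tetrahedral intermediate that collapses to the ketone only on work-up, so neither over-addition nor epimerisation occurs.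

Step 6
Reactants: 12 (1E,3S,4S)-4-ethyl-3-hydroxy-1-phenyl-9-(1H-pyrrol-1-yl)non-1-en-5-one; 13 2-methylprop-2-enoyl chloride
Product: 14 (1E,3S,4S)-4-ethyl-5-oxo-1-phenyl-9-(1H-pyrrol-1-yl)non-1-en-3-yl 2-methylprop-2-enoate
Conditions: Et3N, DMAP (cat.), CH2Cl2, −20 → 0 °C
Reagents that add atoms: none
Why: DMAP-catalysed O-acylation of the secondary allylic alcohol, run cold so that esterification outpaces β-elimination of the β-acyloxy ketone.

Step 7
Reactants: 14 (1E,3S,4S)-4-ethyl-5-oxo-1-phenyl-9-(1H-pyrrol-1-yl)non-1-en-3-yl 2-methylprop-2-enoate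
Product: 15 (5S)-3-methyl-5-[(3S)-4-oxo-8-(1H-pyrrol-1-yl)octan-3-yl]furan-2(5H)-one
Conditions: second-generation Grubbs catalyst RuCl2(=CHPh)(H2IMes)(PCy3) (5 mol %), toluene, 80 °C
Reagents that add atoms: none
Why: Ring-closing metathesis of the methacrylate with the styrenyl alkene gives the α-methylbutenolide and styrene; both stereocentres are spectators.

Step 8
Reactants: 15 (5S)-3-methyl-5-[(3S)-4-oxo-8-(1H-pyrrol-1-yl)octan-3-yl]furan-2(5H)-one
Product: 18 8,9-didehydro core lactone (10R,11R,12S,13S), via tertiary carbinol 16 (not isolated), via vinylpyrrole 17 (not isolated)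
Conditions: Sc(OTf)3 (10 mol %), 4 Å MS, ClCH2CH2Cl (0.005 M), 23 → 60 °C
Reagents that add atoms: none
Why: Proposed new method: a Lewis-acid domino that joins two known pyrrole reactions (cyclodehydration of N-(oxoalkyl)pyrroles to annulated vinylpyrroles, and Friedel–Crafts conjugate addition of pyrroles to butenolides): pyrrole C2 attacks the ketone to close the azepine, the carbinol 16 dehydrates toward the ring CH2 to the 8,9-ene 17 (C10 stays sp3), and the adjacent pyrrole C1 then adds to the butenolide in a 6-(enolendo)-exo-trig Michael closure in which the tether forces H12 cis to H11 and exo-face protonation of the lactone enol places the C13 methyl on the concave face.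

Step 9
Reactants: 18 8,9-didehydro core lactone (10R,11R,12S,13S)
Product: 19 core lactone (9S,10R,11R,12S,13S)
Conditions: H2 (1 atm), 10 % Pd/C, EtOAc, 23 °C
Reagents that add atoms: none
Why: Heterogeneous syn-hydrogenation of the styrene-type C8=C9 bond from the convex face, opposite the cis-fused lactone and the C10 ethyl group, sets C9 with H9 cis to H10, H11 and H12.

Step 10
Reactants: 20 (S)-2-methylbutanedioic acid
Product: 21 (3S)-3-methyloxolane-2,5-dione
Conditions: AcCl, reflux
Reagents that add atoms: none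
Why: Cyclodehydration of the diacid to the anhydride through a mixed anhydride; the stereocentre is not enolised under these conditions.

Step 11
Reactants: 19 core lactone (9S,10R,11R,12S,13S); 21 (3S)-3-methyloxolane-2,5-dione
Product: 22 (2S)-2-methyl-4-oxo-4-[(9S,10R,11R,12S,13S)-core-3-yl]butanoic acid
Conditions: AlCl3 (2.5 equiv), CH2Cl2, 0 °C; cold aq. work-up
Reagents that add atoms: none
Why: Friedel–Crafts acylation at the only free pyrrole α-position (C3), with the arene attacking the less hindered anhydride carbonyl (remote from the methyl group), so the pool stereocentre becomes C20 unchanged.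

Step 12
Reactants: 22 (2S)-2-methyl-4-oxo-4-[(9S,10R,11R,12S,13S)-core-3-yl]butanoic acid
Product: 24 Epibisdehydroneotuberostemonine J, via hydroxy acid 23 (not isolated)
Conditions: RuCl[(R,R)-TsDPEN](p-cymene) (2 mol %), HCO2Na, H2O/MeOH, 40 °C; acidify to pH 5 and extract; then N,N'-diisopropylcarbodiimide, DMAP (cat.), CH2Cl2, 0 °C
Reagents that add atoms: none
Why: Noyori–Ikariya asymmetric transfer hydrogenation of the heteroaryl ketone under catalyst control (the (R,R)-ligand gives the 18R carbinol by the aryl ketone model) in non-acidic medium, then carbodiimide lactonisation by acyl activation, which retains C18 and C20 and so gives the trans pendant lactone.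

**Compound list**

1 | (4R)-4-benzyl-1,3-oxazolidin-2-one | O=C1N[C@H](Cc2ccccc2)CO1 | starting material
2 | butanoyl chloride | CCCC(Cl)=O | starting material
3 | (4R)-4-benzyl-3-butanoyl-1,3-oxazolidin-2-one | CCCC(=O)N1[C@H](Cc2ccccc2)COC1=O | intermediate
4 | (E)-cinnamaldehyde | O=C/C=C/c1ccccc1 | starting material
5 | (4R)-4-benzyl-3-[(2S,3S,4E)-2-ethyl-5-phenyl-3-(trimethylsilyloxy)pent-4-enoyl]-1,3-oxazolidin-2-one | CC[C@H](C(=O)N1[C@H](Cc2ccccc2)COC1=O)[C@@H](O[Si](C)(C)C)/C=C/c1ccccc1 | intermediate (not isolated)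
6 | (4R)-4-benzyl-3-[(2S,3S,4E)-2-ethyl-3-hydroxy-5-phenylpent-4-enoyl]-1,3-oxazolidin-2-one | CC[C@H](C(=O)N1[C@H](Cc2ccccc2)COC1=O)[C@@H](O)/C=C/c1ccccc1 | intermediate
7 | (2S,3S,4E)-2-ethyl-3-hydroxy-N-methoxy-N-methyl-5-phenylpent-4-enamide | CC[C@H](C(=O)N(C)OC)[C@@H](O)/C=C/c1ccccc1 | intermediate
8 | 1H-pyrrole | c1cc[nH]c1 | starting material
9 | 1,4-dibromobutane | BrCCCCBr | starting material
10 | 1-(4-bromobutyl)-1H-pyrrole | BrCCCCn1cccc1 | intermediate
11 | [4-(1H-pyrrol-1-yl)butyl]magnesium bromide | Br[Mg]CCCCn1cccc1 | intermediate (not isolated)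
12 | (1E,3S,4S)-4-ethyl-3-hydroxy-1-phenyl-9-(1H-pyrrol-1-yl)non-1-en-5-one | CC[C@H](C(=O)CCCCn1cccc1)[C@@H](O)/C=C/c1ccccc1 | intermediate
13 | 2-methylprop-2-enoyl chloride (methacryloyl chloride) | CC(=C)C(Cl)=O | starting material
14 | (1E,3S,4S)-4-ethyl-5-oxo-1-phenyl-9-(1H-pyrrol-1-yl)non-1-en-3-yl 2-methylprop-2-enoate | CC[C@H](C(=O)CCCCn1cccc1)[C@@H](OC(=O)C(C)=C)/C=C/c1ccccc1 | intermediate
15 | (5S)-3-methyl-5-[(3S)-4-oxo-8-(1H-pyrrol-1-yl)octan-3-yl]furan-2(5H)-one | CC[C@H](C(=O)CCCCn1cccc1)[C@H]1OC(=O)C(C)=C1 | intermediate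
16 | (5S)-5-[(1S)-1-(9-hydroxy-6,7,8,9-tetrahydro-5H-pyrrolo[1,2-a]azepin-9-yl)propyl]-3-methylfuran-2(5H)-one (both carbinol epimers) | CC[C@H](C1(O)CCCCn2cccc12)[C@H]1OC(=O)C(C)=C1 | intermediate (not isolated)
17 | (5S)-5-[(1R)-1-(6,7-dihydro-5H-pyrrolo[1,2-a]azepin-9-yl)propyl]-3-methylfuran-2(5H)-one | CC[C@H](C1=CCCCn2cccc12)[C@H]1OC(=O)C(C)=C1 | intermediate (not isolated)
18 | 8,9-didehydro core lactone: pyrrole-fused azepine with C8=C9, carbocycle and cis-fused α-methyl-γ-lactone, C3–H; (10R,11R,12S,13S), H11/H12/H13 cis | CC[C@H]1[C@H]2OC(=O)[C@@H](C)[C@H]2c2ccn3c2C1=CCCC3 | intermediate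
19 | core lactone, C3–H; (9S,10R,11R,12S,13S), H9/H10/H11/H12/H13 all cis | CC[C@H]1[C@H]2OC(=O)[C@@H](C)[C@H]2c2ccn3c2[C@H]1CCCC3 | intermediate
20 | (S)-2-methylbutanedioic acid ((S)-methylsuccinic acid) | C[C@@H](CC(=O)O)C(=O)O | starting material
21 | (3S)-3-methyloxolane-2,5-dione ((S)-methylsuccinic anhydride) | C[C@H]1CC(=O)OC1=O | intermediate
22 | (2S)-2-methyl-4-oxo-4-[(9S,10R,11R,12S,13S)-core-3-yl]butanoic acid | CC[C@H]1[C@H]2OC(=O)[C@@H](C)[C@H]2c2cc(C(=O)C[C@H](C)C(=O)O)n3c2[C@H]1CCCC3 | intermediate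
23 | (2S,4R)-4-hydroxy-2-methyl-4-[(9S,10R,11R,12S,13S)-core-3-yl]butanoic acid | CC[C@H]1[C@H]2OC(=O)[C@@H](C)[C@H]2c2cc([C@H](O)C[C@H](C)C(=O)O)n3c2[C@H]1CCCC3 | intermediate (not isolated)
24 | Epibisdehydroneotuberostemonine J (9S,10R,11R,12S,13S,18R,20S) | CC[C@H]1[C@H]2OC(=O)[C@@H](C)[C@H]2c2cc([C@H]3C[C@H](C)C(=O)O3)n3c2[C@H]1CCCC3 | target

**Step count and risks**

Total: 12 steps. Longest linear sequence: 10 steps (1, 2, 3, 5, 6, 7, 8, 9, 11, 12).

Step 8 is the most likely to fail. The seven-membered Friedel–Crafts closure is slow and competes with oligomerisation at the free pyrrole α-position. Ketone 15 can lose the lactone carboxylate by β-elimination or epimerise at C10. The alkene can migrate to C9=C10, after which loss of the allylic lactone oxygen would aromatise the carbocycle. Exo-face protonation at C13 is a kinetic preference, not a guarantee. The fallback sets out from 7 and 8 and comes back at 18; it builds the azepine by metathesis instead of Friedel–Crafts chemistry. Pyrrole 8 is N-alkylated with 5-bromopent-1-ene (NaH, DMF) to 1-(pent-4-en-1-yl)-1H-pyrrole F1. C2-lithiation (nBuLi, TMEDA, THF) and addition to 7 gives (2S,3S,4E)-2-ethyl-3-hydroxy-1-[1-(pent-4-en-1-yl)-1H-pyrrol-2-yl]-5-phenylpent-4-en-1-one F2. Methylenation of the ketone (Cp2TiMe2, toluene, 70 °C) gives (1E,3S,4R)-4-ethyl-5-[1-(pent-4-en-1-yl)-1H-pyrrol-2-yl]-1-phenylhexa-1,5-dien-3-ol F3, and esterification with 13 gives (1E,3S,4R)-4-ethyl-5-[1-(pent-4-en-1-yl)-1H-pyrrol-2-yl]-1-phenylhexa-1,5-dien-3-yl 2-methylprop-2-enoate F4. A double ring-closing metathesis (second-generation Hoveyda–Grubbs catalyst RuCl2(=CH-C6H4-2-OiPr)(H2IMes), toluene, 80 °C) closes butenolide and azepine to give 17, now isolated, and Sc(OTf)3 then has to effect only the Michael closure to 18.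

Step 12 is the second risk. The N-alkyl 2-acylpyrrole is a vinylogous amide and may be too unreactive toward the Ru–H catalyst, and the pyrrolyl carbinol 23 can ionise and scramble C18. The fallback sets out from 22 and comes back at 24; it reduces an ester with a Lewis-acidic borane system instead. Acid 22 is esterified (TMSCHN2, MeOH/toluene) to methyl (2S)-2-methyl-4-oxo-4-[(9S,10R,11R,12S,13S)-core-3-yl]butanoate F5. Oxazaborolidine reduction ((S)-2-methyl-CBS-oxazaborolidine, catecholborane, toluene, −78 °C), in which boron coordination activates the electron-rich ketone, gives methyl (2S,4R)-4-hydroxy-2-methyl-4-[(9S,10R,11R,12S,13S)-core-3-yl]butanoate F6. Warming F6 with 2-hydroxypyridine (cat.) in toluene closes the lactone to 24.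

Step 11 is the third risk. The anhydride may open at the wrong carbonyl, and AlCl3 may damage the lactone or the pyrrole. The fallback sets out from 21 (with 19) and comes back at 22; the regiochemistry is fixed before the pyrrole is involved, and the acylation is a Vilsmeier–Haack reaction with an amide. Anhydride 21 is opened with Me2NH (THF, 0 °C, attack at the unhindered carbonyl) to (2S)-4-(dimethylamino)-2-methyl-4-oxobutanoic acid F7. Benzylation (BnBr, K2CO3, DMF) gives benzyl (2S)-4-(dimethylamino)-2-methyl-4-oxobutanoate F8. Treatment of 19 with F8 and POCl3 (ClCH2CH2Cl, 60 °C; aq. NaOAc) gives benzyl (2S)-2-methyl-4-oxo-4-[(9S,10R,11R,12S,13S)-core-3-yl]butanoate F9, and hydrogenolysis (H2, Pd/C, EtOAc) returns 22.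

**Further compounds**

F1 | step 8 | 1-(pent-4-en-1-yl)-1H-pyrrole | C=CCCCn1cccc1
F2 | step 8 | (2S,3S,4E)-2-ethyl-3-hydroxy-1-[1-(pent-4-en-1-yl)-1H-pyrrol-2-yl]-5-phenylpent-4-en-1-one | CC[C@H](C(=O)c1cccn1CCCC=C)[C@@H](O)/C=C/c1ccccc1
F3 | step 8 | (1E,3S,4R)-4-ethyl-5-[1-(pent-4-en-1-yl)-1H-pyrrol-2-yl]-1-phenylhexa-1,5-dien-3-ol | CC[C@H](C(=C)c1cccn1CCCC=C)[C@@H](O)/C=C/c1ccccc1
F4 | step 8 | (1E,3S,4R)-4-ethyl-5-[1-(pent-4-en-1-yl)-1H-pyrrol-2-yl]-1-phenylhexa-1,5-dien-3-yl 2-methylprop-2-enoate | CC[C@H](C(=C)c1cccn1CCCC=C)[C@@H](OC(=O)C(C)=C)/C=C/c1ccccc1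
F5 | step 12 | methyl (2S)-2-methyl-4-oxo-4-[(9S,10R,11R,12S,13S)-core-3-yl]butanoate | CC[C@H]1[C@H]2OC(=O)[C@@H](C)[C@H]2c2cc(C(=O)C[C@H](C)C(=O)OC)n3c2[C@H]1CCCC3
F6 | step 12 | methyl (2S,4R)-4-hydroxy-2-methyl-4-[(9S,10R,11R,12S,13S)-core-3-yl]butanoate | CC[C@H]1[C@H]2OC(=O)[C@@H](C)[C@H]2c2cc([C@H](O)C[C@H](C)C(=O)OC)n3c2[C@H]1CCCC3
F7 | step 11 | (2S)-4-(dimethylamino)-2-methyl-4-oxobutanoic acid | C[C@@H](CC(=O)N(C)C)C(=O)O
F8 | step 11 | benzyl (2S)-4-(dimethylamino)-2-methyl-4-oxobutanoate | C[C@@H](CC(=O)N(C)C)C(=O)OCc1ccccc1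
F9 | step 11 | benzyl (2S)-2-methyl-4-oxo-4-[(9S,10R,11R,12S,13S)-core-3-yl]butanoate | CC[C@H]1[C@H]2OC(=O)[C@@H](C)[C@H]2c2cc(C(=O)C[C@H](C)C(=O)OCc4ccccc4)n3c2[C@H]1CCCC3
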